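(Readings and results stem from a simulated flask for an exercise; the scatter is artificial.)

The closed flask holds a racemate with a single-handed free catalyst and a racemization catalyst, and the thing to watch is how much of the reacted substrate turns up as left-handed product.

| flask | left-handed substrate | right-handed substrate | reagent | free catalyst | racemization catalyst | remark | time |
|---|---|---|---|---|---|---|---|
| larch | 0.020 M | 0.020 M | 4 equiv | 0.17 mol% | 1 mol% | run made earlier |  |
| cedar | 0.020 M | 0.020 M | 4 equiv | 0.66 mol% | 1 mol% | run made earlier |  |
| flask | 0.020 M | 0.020 M | 4.00 equiv | 0.33 mol% | 1 mol% |  | 10 d |

| run | time / d | left-handed product / % | left-handed substrate / % |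
|---|---|---|---|
| larch | 2.50 | 15.7 | 38.7 |
| larch | 3.00 | 15.9 | 37.0 |
| larch | 5.00 | 23.5 | 31.0 |
| larch | 6.00 | 27.3 | 26.7 |
| cedar | 2.50 | 37.7 | 21.6 |
| cedar | 3.00 | 39.4 | 18.3 |
| cedar | 5.00 | 48.2 | 9.3 |
| cedar | 6.00 | 51.3 | 7.9 |

(readings scatter by 1 percentage point)

- free catalyst is single-handed; left-handed substrate and right-handed substrate are mirror images of each other, charged as a racemate, each of them at the stated concentration
- the earlier runs were read with a standard deviation of 1 percentage point

* the moment within 10 d at which there is most left-handed product
* the amount of left-handed product, in percent of the left-handed substrate and right-handed substrate together charged, at that time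

Take the symmetric case as the zero of the scale. Suppose the racemization catalyst keeps the two substrates equal, so that each reading of left-handed substrate also gives the unseen right-handed one. The reacted part is then the charge less both, and a catalyst without preference would turn 0.5 of it into left-handed product. The left share, left-handed product over that reacted part, reads 0.618 when pooled over the readings of both runs, a selectivity factor of 1.62. At 6.00 d the larch reading gives 0.586 and the cedar reading 0.609, though the free catalyst loading of cedar is 3.88 times that of larch.

Next comes the substrate left. Read as plain decay up to 6.00 d, larch falls at 0.105 d⁻¹ and cedar at 0.308 d⁻¹, a rise of 2.93, less than the catalyst's 3.88. Their geometric mean would leave 8.28% left-handed substrate in the flask at 10 d.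

The weak link is that constant pace, and reagent is consumed too. It is charged at 2.00 equivalents on both substrates together, so, with one reagent taken per substrate reacted, the fraction of reagent left is the mean of one and the fraction of substrate left. If the rate follows substrate, reagent and catalyst, the logarithm of reagent left over substrate left, each as a fraction of its charge, grows evenly with time and catalyst. It stands at 0.362 in larch and 1.30 in cedar, a rise of 3.59, nearer the catalyst's ratio. Scaled to the flask it reaches 1.13, which leaves 19.3% of both substrates and 59.6% of the reagent. My reckoning is therefore 49.9% left-handed product, highest at the limit of 10 d, with 19.3% of both substrates reckoned still unreacted there.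

The forecast gives 49% (range 45.5% to 52%) at 10 d (range 9.5 d to 10 d), its ground for that moment being that “Nothing consumes product, so it still rises slowly at the time limit”.

The flask gives 49.7% of left-handed product at 10.0 d.

    reagent + free catalyst + right-handed substrate → free catalyst + right-handed product (k = 22.0 M⁻² min⁻¹)
    left-handed substrate + racemization catalyst ⇌ right-handed substrate + racemization catalyst, rate k2*[racemization catalyst]*[left-handed substrate] forward; the back reaction follows from the equilibrium constant (k = 79.0 M⁻¹ min⁻¹)
    reagent + free catalyst + left-handed substrate → free catalyst + left-handed product (k = 36.0 M⁻² min⁻¹)

Beside it the flask holds 30.4% of right-handed product, so the left share of its products is 0.620. With 0.56 mol% of free catalyst, the neighbouring flask has 4.17% of left-handed substrate at 10.0 d. The left share 0.618, applied to the charge less both substrates, gives 56.6% there, and that flask holds 56.8% of left-handed product.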